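**Retrosynthetic overview**
1. Target 29 ⇐ desilylation ⇐ 1,4-reduction of α-methylene lactone 27 (sets C11) ⇐ ring-closing metathesis of triene 26 at the Z C1=C10 olefin (ten-membered ring, formed last).
2. 26 ⇐ key C–O step: acylative lactone transposition of 12,8-olide 19 with acid 23, which forms the 12,6-lactone ring and the C8–O ester in one operation.
3. 19 ⇐ zinc Barbier union (C6–C7) of bromomethyl butenolide 10 with achiral lactol 15; the C8 centre of 10 sets C7 and C6.
4. 10 ⇐ acrolein (Brown methallylation, esterification, RCM); 15 ⇐ 4-bromofuran-2(5H)-one (Negishi, i-Bu2AlH); 23 ⇐ (S)-β-methyl-γ-butyrolactone.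
5. Ring order: butenolide (12,8-lactone) → 12,6-lactone (by transposition) → ten-membered carbocycle.

Assumption: the SMILES is read literally, so C1=C10 is Z (C2 and C9 cis), C4=C5 has C15 cis to C6, and the centres are 6R,7R,8S,11S,3'S. Germacrane numbering (C1–C15) is used for positions. H2IMes = 1,3-dimesitylimidazolidin-2-ylidene.

**Step 1**
Reactants: 1 acrolein; 2 2-methylallylmagnesium chloride; 3 (−)-B-methoxydiisopinocampheylborane
Product: 6 (3S)-5-methylhexa-1,5-dien-3-ol, via B-(2-methylallyl)diisopinocampheylborane 4 (not isolated), via homoallyl borinate 5 (not isolated)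
Conditions: 3 + 2, Et2O, −78 → 25 °C; 1, −78 °C; 3 M NaOH, 30% H2O2, 25 °C
Reagents that add atoms: none
Why: Brown asymmetric allylboration, in which the borane from 3 delivers the methallyl group through a closed chair transition state to the Si face of acrolein and so sets C8 as S (about 92–95% ee expected).

**Step 2**
Reactants: 6; 7 2-(bromomethyl)prop-2-enoic acid
Product: 9 (3S)-5-methylhexa-1,5-dien-3-yl 2-(bromomethyl)prop-2-enoate, via O-acylisourea 8 (not isolated)
Conditions: N,N'-diisopropylcarbodiimide (DIC), DMAP (5 mol %), CH2Cl2, 0 °C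
Reagents that add atoms: none
Why: Steglich esterification at 0 °C with little DMAP acylates the secondary alcohol without breaking its C–O bond (C8 unchanged) and spares the allylic bromide.

**Step 3**
Reactants: 9
Product: 10 (5S)-3-(bromomethyl)-5-(2-methylprop-2-en-1-yl)furan-2(5H)-one
Conditions: second-generation Hoveyda–Grubbs catalyst RuCl2(H2IMes)(=CH-C6H4-2-O-i-Pr) (5 mol %), toluene (10 mM), 80 °C
Reagents that add atoms: none
Why: Ring-closing metathesis of the acrylate with the vinyl group is the only feasible closure, because the methallyl group could only give a cyclobutene or a tetrasubstituted olefin, so the butenolide forms with C8 untouched.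

**Step 4**
Reactants: 11 4-bromofuran-2(5H)-one; 12 but-3-en-1-ylzinc bromide
Product: 13 4-(but-3-en-1-yl)furan-2(5H)-one
Conditions: Pd(PPh3)4 (3 mol %), THF, 50 °C
Reagents that add atoms: none
Why: Negishi coupling of the vinylogous acyl bromide (fast oxidative addition to zerovalent palladium) with a primary alkylzinc locks the later C4=C5 geometry inside the ring, with C15–O and C6 cis.

**Step 5**
Reactants: 13
Product: 15 4-(but-3-en-1-yl)-2,5-dihydrofuran-2-ol, via aluminium lactolate 14 (not isolated)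
Conditions: i-Bu2AlH (1.1 equiv), CH2Cl2, −78 °C; aq KNaC4H4O6, 0 °C; used crude at once
Reagents that add atoms: none
Why: Partial lactone reduction stops at the tetrahedral aluminium lactolate at −78 °C, and neutral tartrate work-up gives the lactol (a masked (Z)-γ-hydroxy enal) without dehydration to the furan.

**Step 6**
Reactants: 10; 15
Product: 18 (4S,5S)-4-[(1R,2Z)-1-hydroxy-3-(hydroxymethyl)hepta-2,6-dien-1-yl]-3-methylidene-5-(2-methylprop-2-en-1-yl)oxolan-2-one, via allylzinc bromide 16 (not isolated), via open-chain hydroxy enal 17 (not isolated)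
Conditions: Zn dust (3 equiv), THF/aq NH4Cl (brought to pH 7 with NH3), 0 → 25 °C, 10 added over 1 h
Reagents that add atoms: none
Why: Aqueous zinc Barbier 2-(alkoxycarbonyl)allylation, in which the ring-locked allylzinc (C8 trans to CH2Zn, an E-crotyl-type reagent) adds through C7 in a Zimmerman–Traxler chair to the enal released from the lactol, anti to the C8 methallyl group (C7 trans to C8) and with anti simple selectivity (C6 R), so C8 alone sets C7 and C6 and no hydroxyl needs protection.

**Step 7**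
Reactants: 18
Product: 19 (4S,5S)-4-[(1R,2Z)-3-({[tert-butyl(dimethyl)silyl]oxy}methyl)-1-hydroxyhepta-2,6-dien-1-yl]-3-methylidene-5-(2-methylprop-2-en-1-yl)oxolan-2-one
Conditions: TBSCl (1.05 equiv), imidazole, CH2Cl2, −20 °C
Reagents that add atoms: tert-butyldimethylsilyl chloride, CC(C)(C)[Si](C)(C)Cl
Why: Selective silylation, since the primary allylic C15 hydroxyl reacts far faster than the hindered secondary C6 hydroxyl.

**Step 8**
Reactants: 20 (4S)-4-methyloxolan-2-one
Product: 23 (3S)-4-{[tert-butyl(dimethyl)silyl]oxy}-3-methylbutanoic acid, via potassium hydroxy carboxylate 21 (not isolated), via bis-silyl compound 22 (not isolated)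
Conditions: KOH (1.0 equiv), MeOH/H2O, 25 °C, evaporate; TBSCl (2.2 equiv), imidazole, DMF, 25 °C; THF/H2O/AcOH (8:1:1), 0 °C, 30 min
Reagents that add atoms: potassium hydroxide, [K+].[OH-]; tert-butyldimethylsilyl chloride, CC(C)(C)[Si](C)(C)Cl
Why: Saponification, exhaustive silylation and selective hydrolysis of the labile silyl ester give the O-protected acid, and the C3' centre is never touched.

**Step 9**
Reactants: 19; 23
Product: 26 (1S)-1-[(2R,3R)-2-[(1Z)-2-({[tert-butyl(dimethyl)silyl]oxy}methyl)hexa-1,5-dien-1-yl]-4-methylidene-5-oxooxolan-3-yl]-3-methylbut-3-en-1-yl (3S)-4-{[tert-butyl(dimethyl)silyl]oxy}-3-methylbutanoate, via anhydride 24 (not isolated), via 8-hydroxy 12,6-olide 25 (not isolated)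
Conditions: 23 (2.6 equiv), DIC (1.3 equiv), CH2Cl2, 0 °C, filter (gives 24); 19, DBU (2 equiv), toluene, 40 °C, 2 h; then 24 over 8 h, DMAP (5 mol %), 40 °C
Reagents that add atoms: none
Why: Proposed new method: an acylative lactone transposition under Curtin–Hammett control, in which DBU reversibly moves the lactone acyl group between O8 and O6 (intramolecular transesterification through a bicyclic tetrahedral intermediate, C6–O and C8–O bonds intact, so no stereocentre is touched) while the slowly added anhydride with DMAP acylates the less hindered C8 hydroxyl of isomer 25 faster than the C6 hydroxyl of 19, which is shielded by the lactone ring and by the cis CH2OTBS group of the Z olefin, so the mixture drains to 26; the closest known reactions are base-mediated translactonization of β-(1-hydroxyalkyl)-γ-butyrolactones and dynamic kinetic acylation of equilibrating alcohols with DMAP and an anhydride.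

**Step 10**
Reactants: 26
Product: 27 (3aR,4S,6Z,10Z,11aR)-10-({[tert-butyl(dimethyl)silyl]oxy}methyl)-6-methyl-3-methylidene-2-oxo-2,3,3a,4,5,8,9,11a-octahydrocyclodeca[b]furan-4-yl (3S)-4-{[tert-butyl(dimethyl)silyl]oxy}-3-methylbutanoate
Conditions: second-generation Hoveyda–Grubbs catalyst RuCl2(H2IMes)(=CH-C6H4-2-O-i-Pr) (15 mol %, in portions), 1,4-benzoquinone (30 mol %), toluene (1 mM), 80 °C
Reagents that add atoms: none
Why: Ring-closing metathesis of the terminal vinyl group with the methallyl group, pre-organized by the trans lactone and the E-configured C4=C5 unit, should give the ring-cis (Z) trisubstituted olefin that medium-ring closures favour, while the exo-methylene and C4=C5 cannot close without an E-cyclooctene or a tetrasubstituted olefin.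

**Step 11**
Reactants: 27
Product: 28 (3S,3aR,4S,6Z,10Z,11aR)-10-({[tert-butyl(dimethyl)silyl]oxy}methyl)-3,6-dimethyl-2-oxo-2,3,3a,4,5,8,9,11a-octahydrocyclodeca[b]furan-4-yl (3S)-4-{[tert-butyl(dimethyl)silyl]oxy}-3-methylbutanoate
Conditions: NaBH4 (2 equiv), MeOH/THF (1:1), −20 → 0 °C; aq NH4Cl
Reagents that add atoms: none
Why: Conjugate (1,4) hydride reduction of the α-methylene lactone, where protonation of the enolate (equilibrated by the methoxide present) leaves the methyl group pseudo-equatorial and trans to the C8 substituent (11S), the outcome trans-fused 12,6-germacranolides generally give, while esters and silyl ethers survive at or below 0 °C.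

**Step 12**
Reactants: 28
Product: 29 (3S,3aR,4S,6Z,10Z,11aR)-10-(hydroxymethyl)-3,6-dimethyl-2-oxo-2,3,3a,4,5,8,9,11a-octahydrocyclodeca[b]furan-4-yl (3S)-4-hydroxy-3-methylbutanoate (CNP0160815.1)
Conditions: HF·pyridine, pyridine/THF, 0 → 25 °C; aq NaHCO3 to pH 7
Reagents that add atoms: none
Why: Buffered fluoride desilylation removes both primary TBS ethers under non-basic conditions, so the freed γ-hydroxy ester neither lactonizes nor migrates and no stereocentre is affected.

**Compound list**
1 | acrolein (prop-2-enal) | C=CC=O | starting material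
2 | 2-methylallylmagnesium chloride | C=C(C)C[Mg]Cl | starting material
3 | (−)-B-methoxydiisopinocampheylborane | COB([C@@H]1C[C@@H]2C[C@H]([C@H]1C)C2(C)C)[C@@H]1C[C@@H]2C[C@H]([C@H]1C)C2(C)C | starting material
4 | B-(2-methylallyl)diisopinocampheylborane (formed in situ) | C=C(C)CB([C@@H]1C[C@@H]2C[C@H]([C@H]1C)C2(C)C)[C@@H]1C[C@@H]2C[C@H]([C@H]1C)C2(C)C | intermediate
5 | diisopinocampheylborinate of (3S)-5-methylhexa-1,5-dien-3-ol (formed in situ) | C=C[C@@H](OB([C@@H]1C[C@@H]2C[C@H]([C@H]1C)C2(C)C)[C@@H]1C[C@@H]2C[C@H]([C@H]1C)C2(C)C)CC(C)=C | intermediate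
6 | (3S)-5-methylhexa-1,5-dien-3-ol | C=C[C@@H](O)CC(C)=C | intermediate
7 | 2-(bromomethyl)prop-2-enoic acid | C=C(CBr)C(=O)O | starting material
8 | O-acylisourea of 7 with DIC (formed in situ) | C=C(CBr)C(=O)OC(=NC(C)C)NC(C)C | intermediate
9 | (3S)-5-methylhexa-1,5-dien-3-yl 2-(bromomethyl)prop-2-enoate | C=C(CBr)C(=O)O[C@H](C=C)CC(C)=C | intermediate
10 | (5S)-3-(bromomethyl)-5-(2-methylprop-2-en-1-yl)furan-2(5H)-one | C=C(C)C[C@@H]1OC(=O)C(CBr)=C1 | intermediate
11 | 4-bromofuran-2(5H)-one | O=C1C=C(Br)CO1 | starting material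
12 | but-3-en-1-ylzinc bromide | C=CCC[Zn]Br | starting material
13 | 4-(but-3-en-1-yl)furan-2(5H)-one | C=CCCC1=CC(=O)OC1 | intermediate
14 | diisobutylaluminium 4-(but-3-en-1-yl)-2,5-dihydrofuran-2-olate (formed in situ) | C=CCCC1=CC(O[Al](CC(C)C)CC(C)C)OC1 | intermediate
15 | 4-(but-3-en-1-yl)-2,5-dihydrofuran-2-ol (racemic hemiacetal) | C=CCCC1=CC(O)OC1 | intermediate
16 | {[(5S)-5-(2-methylprop-2-en-1-yl)-2-oxo-2,5-dihydrofuran-3-yl]methyl}zinc bromide (formed in situ) | C=C(C)C[C@@H]1OC(=O)C(C[Zn]Br)=C1 | intermediate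
17 | (2Z)-3-(hydroxymethyl)hepta-2,6-dienal (open form of 15, formed in situ) | O=C/C=C(CO)/CCC=C | intermediate
18 | (4S,5S)-4-[(1R,2Z)-1-hydroxy-3-(hydroxymethyl)hepta-2,6-dien-1-yl]-3-methylidene-5-(2-methylprop-2-en-1-yl)oxolan-2-one | C=C(C)C[C@@H]1OC(=O)C(=C)[C@H]1[C@H](O)/C=C(CO)/CCC=C | intermediate
19 | (4S,5S)-4-[(1R,2Z)-3-({[tert-butyl(dimethyl)silyl]oxy}methyl)-1-hydroxyhepta-2,6-dien-1-yl]-3-methylidene-5-(2-methylprop-2-en-1-yl)oxolan-2-one | C=C(C)C[C@@H]1OC(=O)C(=C)[C@H]1[C@H](O)/C=C(CO[Si](C)(C)C(C)(C)C)/CCC=C | intermediate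
20 | (4S)-4-methyloxolan-2-one ((S)-β-methyl-γ-butyrolactone) | O=C1C[C@H](C)CO1 | starting material
21 | potassium (3S)-4-hydroxy-3-methylbutanoate (formed in situ) | [K+].[O-]C(=O)C[C@H](C)CO | intermediate
22 | tert-butyldimethylsilyl (3S)-4-{[tert-butyl(dimethyl)silyl]oxy}-3-methylbutanoate (formed in situ) | CC(C)(C)[Si](C)(C)OC(=O)C[C@H](C)CO[Si](C)(C)C(C)(C)C | intermediate
23 | (3S)-4-{[tert-butyl(dimethyl)silyl]oxy}-3-methylbutanoic acid | OC(=O)C[C@H](C)CO[Si](C)(C)C(C)(C)C | intermediate
24 | (3S)-4-{[tert-butyl(dimethyl)silyl]oxy}-3-methylbutanoic anhydride (formed in situ) | CC(C)(C)[Si](C)(C)OC[C@@H](C)CC(=O)OC(=O)C[C@H](C)CO[Si](C)(C)C(C)(C)C | intermediate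
25 | (4R,5R)-5-[(1Z)-2-({[tert-butyl(dimethyl)silyl]oxy}methyl)hexa-1,5-dien-1-yl]-4-[(1S)-1-hydroxy-3-methylbut-3-en-1-yl]-3-methylideneoxolan-2-one (formed in situ) | C=C(C)C[C@H](O)[C@H]1C(=C)C(=O)O[C@@H]1/C=C(CO[Si](C)(C)C(C)(C)C)/CCC=C | intermediate
26 | (1S)-1-[(2R,3R)-2-[(1Z)-2-({[tert-butyl(dimethyl)silyl]oxy}methyl)hexa-1,5-dien-1-yl]-4-methylidene-5-oxooxolan-3-yl]-3-methylbut-3-en-1-yl (3S)-4-{[tert-butyl(dimethyl)silyl]oxy}-3-methylbutanoate | C=C(C)C[C@H](OC(=O)C[C@H](C)CO[Si](C)(C)C(C)(C)C)[C@H]1C(=C)C(=O)O[C@@H]1/C=C(CO[Si](C)(C)C(C)(C)C)/CCC=C | intermediate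
27 | (3aR,4S,6Z,10Z,11aR)-10-({[tert-butyl(dimethyl)silyl]oxy}methyl)-6-methyl-3-methylidene-2-oxo-2,3,3a,4,5,8,9,11a-octahydrocyclodeca[b]furan-4-yl (3S)-4-{[tert-butyl(dimethyl)silyl]oxy}-3-methylbutanoate | C/C1=C/CC/C(CO[Si](C)(C)C(C)(C)C)=C/[C@H]2OC(=O)C(=C)[C@@H]2[C@@H](OC(=O)C[C@H](C)CO[Si](C)(C)C(C)(C)C)C1 | intermediate
28 | (3S,3aR,4S,6Z,10Z,11aR)-10-({[tert-butyl(dimethyl)silyl]oxy}methyl)-3,6-dimethyl-2-oxo-2,3,3a,4,5,8,9,11a-octahydrocyclodeca[b]furan-4-yl (3S)-4-{[tert-butyl(dimethyl)silyl]oxy}-3-methylbutanoate | C/C1=C/CC/C(CO[Si](C)(C)C(C)(C)C)=C/[C@H]2OC(=O)[C@@H](C)[C@@H]2[C@@H](OC(=O)C[C@H](C)CO[Si](C)(C)C(C)(C)C)C1 | intermediate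
29 | (3S,3aR,4S,6Z,10Z,11aR)-10-(hydroxymethyl)-3,6-dimethyl-2-oxo-2,3,3a,4,5,8,9,11a-octahydrocyclodeca[b]furan-4-yl (3S)-4-hydroxy-3-methylbutanoate | C/C1=C/CC/C(CO)=C/[C@H]2OC(=O)[C@@H](C)[C@@H]2[C@@H](OC(=O)C[C@H](C)CO)C1 | target

**Count**
Total: 12 steps. Longest linear sequence: 9 steps (1, 2, 3, 6, 7, 9, 10, 11, 12).

**Steps most likely to fail, with fallbacks**

Step 9 (proposed acylative lactone transposition). The 19/25 equilibrium may lie on the wrong side, the C6 hydroxyl may be acylated competitively, or DBU may attack the exo-methylene. The fallback uses known chemistry, sets out from 19 and returns at 26. Compound 19 alone is equilibrated with DBU (0.3 equiv, toluene, 40 °C, no acyl donor). The translactonized alcohol 25 is separated from 19 on silica and the recovered 19 is resubmitted. Isolated 25 is then esterified with acid 23 (DIC, DMAP, CH2Cl2, 0 °C), where the lactone does not migrate. This fallback makes no compound outside the list (F0).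

Step 10 (ten-membered ring-closing metathesis). Oligomerization or a wrong olefin geometry are the risks. The fallback sets out from 19 and returns at 27, closing the carbocycle before the lactone switch. Metathesis of 19 (same ruthenium catalyst, 1 mM, toluene, 80 °C) gives (3aS,4R,5Z,9Z,11aS)-6-({[tert-butyl(dimethyl)silyl]oxy}methyl)-4-hydroxy-10-methyl-3-methylidene-3a,4,7,8,11,11a-hexahydrocyclodeca[b]furan-2(3H)-one F1. In 19 the two olefin arms sit on the vicinal trans carbons C7 and C8 of the other lactone and no bulky ester flanks the methallyl group. The lactone transposition and acylation of step 9 (or its stepwise fallback) with anhydride 24 on F1 then gives 27.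

Step 6 (Barbier coupling with the lactol). The lactol may dehydrate to the furan, and the diastereoselectivity may be lower in water. The fallback sets out from 13 and returns at 19, so step 7 is no longer needed. Butenolide 13 is opened with Me2AlN(OMe)Me (from AlMe3 and MeNH(OMe)·HCl) to (2Z)-3-(hydroxymethyl)-N-methoxy-N-methylhepta-2,6-dienamide F2. Silylation (TBSCl, imidazole) gives (2Z)-3-({[tert-butyl(dimethyl)silyl]oxy}methyl)-N-methoxy-N-methylhepta-2,6-dienamide F3. Reduction with i-Bu2AlH (THF, −78 °C) gives (2Z)-3-({[tert-butyl(dimethyl)silyl]oxy}methyl)hepta-2,6-dienal F4. F4 is coupled with bromide 10 under anhydrous Nozaki–Hiyama conditions (CrCl2, THF, 25 °C), which uses the same ring-locked allyl metal and chair transition state but no lactol and no aqueous medium, giving 19 directly.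

**Further compounds**
F0 | step 9 | none | none
F1 | step 10 | (3aS,4R,5Z,9Z,11aS)-6-({[tert-butyl(dimethyl)silyl]oxy}methyl)-4-hydroxy-10-methyl-3-methylidene-3a,4,7,8,11,11a-hexahydrocyclodeca[b]furan-2(3H)-one | C/C1=C/CC/C(CO[Si](C)(C)C(C)(C)C)=C/[C@@H](O)[C@@H]2C(=C)C(=O)O[C@H]2C1
F2 | step 6 | (2Z)-3-(hydroxymethyl)-N-methoxy-N-methylhepta-2,6-dienamide | CON(C)C(=O)/C=C(CO)/CCC=C
F3 | step 6 | (2Z)-3-({[tert-butyl(dimethyl)silyl]oxy}methyl)-N-methoxy-N-methylhepta-2,6-dienamide | CON(C)C(=O)/C=C(CO[Si](C)(C)C(C)(C)C)/CCC=C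
F4 | step 6 | (2Z)-3-({[tert-butyl(dimethyl)silyl]oxy}methyl)hepta-2,6-dienal | O=C/C=C(CO[Si](C)(C)C(C)(C)C)/CCC=C
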